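**Retrosynthetic overview**

1. Endgame: the β-hydroxy ketone is unmasked last (acetonide off, MnO2 oxidation of the benzylic carbinol, buffered desilylation), so the labile carbon alpha to the ketone stays a non-enolisable benzylic CH until the end.
2. Key disconnection: the 3,7-dioxabicyclo[3.3.0]octane is opened at the bridgehead–bridgehead C–C bond and at the O–CH bond of the carbon that carries the dihydrobenzofuranyl group. This gives an acyclic (E)-cinnamyl ether of a 1-aryl-2,3-epoxypropan-1-ol; Cp2TiCl then I2 re-forms both bonds in one flask (ring 1 by 5-exo radical closure, ring 2 by ether closure).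
3. Enabling feature: in ring 2 the bridgehead CH, its CH2 and the ring oxygen are a latent oxirane, and the benzylic carbon that this oxygen must reach is para to the dihydrobenzofuran ring oxygen, which stabilises radical and cation there. The oxirane carbon becomes planar, so both oxirane epimers converge, and the single carbinol centre (catalytic asymmetric vinylation) dictates the three new centres.
4. Fragments, both from 2-allyl-4-bromo-6-methoxyphenol and joined by Williamson etherification: the western epoxy alcohol (Evans syn-aldol sets the carbon alpha to the future ketone; acetonide; formylation; vinylation; epoxidation) and the eastern cinnamyl bromide (cis-dihydrobenzofuran by dirhodium-carbenoid C–H insertion; Suzuki–Miyaura coupling).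
5. Ring order: dihydrobenzofuran (step 17), then tetrahydrofuran ring 1 and ring 2 of the furofuran (step 23); the dioxane acetonide is a temporary ring (steps 9 to 24).

Key step: step 23

Assumption 1: the SMILES is taken literally, so the dihydrobenzofuran carries aryl and hydroxymethyl cis (2S,3S), the furofuran is exo,exo (1S,3aR,4S,6aR) and the carbon alpha to the ketone is S.
Assumption 2: the hand of the dirhodium catalyst in step 17 is assigned by analogy with related 2-benzyloxyaryl diazoacetates; if the antipode forms, Rh2(S-PTTL)4 is used instead.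

**Route**

Step 1
Reactants: 1 vanillin
Product: 2 3-methoxy-4-(triisopropylsilyloxy)benzaldehyde
Conditions: i-Pr3SiCl, imidazole, DMF, rt
Reagents that add atoms: chlorotriisopropylsilane, CC(C)[Si](Cl)(C(C)C)C(C)C
Why: Imidazole-promoted O-silylation of the phenol; the TIPS ether should withstand the boron aldol, hydride, organolithium, peracid and mild-acid steps and fall to buffered fluoride at the end.

Step 2
Reactants: 2 3-methoxy-4-(triisopropylsilyloxy)benzaldehyde
Product: 3 [3-methoxy-4-(triisopropylsilyloxy)phenyl]methanol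
Conditions: NaBH4, MeOH, 0 °C
Reagents that add atoms: none
Why: Borohydride reduction of the aryl aldehyde gives the benzylic alcohol needed as Mitsunobu partner; no stereocentre is formed.

Step 3
Reactants: 4 2-allyl-6-methoxyphenol
Product: 5 2-allyl-4-bromo-6-methoxyphenol
Conditions: NBS, MeCN, 0 °C
Reagents that add atoms: N-bromosuccinimide, O=C1CCC(=O)N1Br
Why: Electrophilic aromatic bromination of a phenol whose two ortho positions are blocked goes para to the hydroxyl and should be much faster at 0 °C than addition to the isolated terminal alkene.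

Step 4
Reactants: 5 2-allyl-4-bromo-6-methoxyphenol
Product: 6 (2-allyl-4-bromo-6-methoxyphenoxy)triisopropylsilane
Conditions: i-Pr3SiOTf, 2,6-lutidine, CH2Cl2, 0 °C to rt
Reagents that add atoms: triisopropylsilyl triflate, CC(C)[Si](OS(=O)(=O)C(F)(F)F)(C(C)C)C(C)C
Why: Silyl triflate silylation overcomes the hindrance of the 2,6-disubstituted phenol.

Step 5
Reactants: 6 (2-allyl-4-bromo-6-methoxyphenoxy)triisopropylsilane
Product: 8 2-[5-bromo-3-methoxy-2-(triisopropylsilyloxy)phenyl]acetic acid, via arylacetaldehyde 7 (not isolated)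
Conditions: O3, MeCN/H2O (9:1), 0 °C; then NaClO2, NaH2PO4, 2-methyl-2-butene, 0 °C to rt
Reagents that add atoms: ozone, O=[O+][O-]; water, O; sodium chlorite, [Na+].[O-]Cl=O
Why: Ozonolysis of the terminal alkene in wet acetonitrile gives the aldehyde directly because water intercepts the carbonyl oxide, and Pinnick oxidation in the same flask should give the acid before the enolisable arylacetaldehyde can condense.

Step 6
Reactants: 8 2-[5-bromo-3-methoxy-2-(triisopropylsilyloxy)phenyl]acetic acid; 9 (R)-4-benzyl-1,3-oxazolidin-2-one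
Product: 11 (R)-4-benzyl-3-{2-[5-bromo-3-methoxy-2-(triisopropylsilyloxy)phenyl]acetyl}-1,3-oxazolidin-2-one, via mixed pivalic anhydride 10 (not isolated)
Conditions: t-BuCOCl, Et3N, THF, −20 to 0 °C; then 9, LiCl, rt
Reagents that add atoms: none
Why: LiCl-assisted N-acylation of the oxazolidinone through the mixed pivalic anhydride installs the Evans auxiliary without strong base.

Step 7
Reactants: 11 N-arylacetyl oxazolidinone; 2 3-methoxy-4-(triisopropylsilyloxy)benzaldehyde
Product: 13 (2R,3R)-syn-aldol adduct, via dibutylboron Z-enolate 12 (not isolated)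
Conditions: Bu2BOTf, i-Pr2NEt, CH2Cl2, −78 to 0 °C; then 2, −78 to 0 °C; then pH 7 buffer, MeOH, H2O2, 0 °C
Reagents that add atoms: none
Why: Evans syn-aldol reaction in which the Z-boron enolate reacts through a closed chair transition state and the (R)-benzyl group blocks one enolate face, which should set C2 as R (the future carbon alpha to the ketone) and the carbinol as R, the latter being of no consequence because it is oxidised in step 25.

Step 8
Reactants: 13 (2R,3R)-syn-aldol adduct
Product: 14 (1R,2S)-2-[5-bromo-3-methoxy-2-(triisopropylsilyloxy)phenyl]-1-[3-methoxy-4-(triisopropylsilyloxy)phenyl]propane-1,3-diol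
Conditions: LiBH4, THF/MeOH, 0 °C
Reagents that add atoms: none
Why: Reductive removal of the auxiliary with LiBH4 should give the primary alcohol faster than the benzylic alpha carbon can epimerise, so that centre is kept (2S by priority change only).

Step 9
Reactants: 14 (1R,2S)-1,3-diol
Product: 15 (4R,5S)-5-[5-bromo-3-methoxy-2-(triisopropylsilyloxy)phenyl]-4-[3-methoxy-4-(triisopropylsilyloxy)phenyl]-2,2-dimethyl-1,3-dioxane
Conditions: Me2C(OMe)2, PPTS (cat.), CH2Cl2, rt
Reagents that add atoms: 2,2-dimethoxypropane, COC(C)(C)OC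
Why: Acid-catalysed transketalisation ties the 1,3-diol into a six-membered acetonide that masks both hydroxyls through the organometallic, basic and radical steps and releases them together later.

Step 10
Reactants: 15 acetonide aryl bromide
Product: 17 3-methoxy-5-[(4R,5S)-4-[3-methoxy-4-(triisopropylsilyloxy)phenyl]-2,2-dimethyl-1,3-dioxan-5-yl]-4-(triisopropylsilyloxy)benzaldehyde, via aryllithium 16 (not isolated)
Conditions: n-BuLi, THF, −78 °C; then DMF, −78 to 0 °C; aq NH4Cl
Reagents that add atoms: N,N-dimethylformamide, CN(C)C=O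
Why: Bromine–lithium exchange at −78 °C followed by formylation with DMF converts the aryl bromide into the aldehyde, the silyl ethers and the acetal being inert to the aryllithium at this temperature.

Step 11
Reactants: 17 western aldehyde
Product: 18 (S)-1-aryl-prop-2-en-1-ol (aryl = ring of 17)
Conditions: Zn(CH=CH2)2, (−)-MIB [(2S)-3-exo-morpholinoisoborneol, 10 mol%], toluene, −30 to 0 °C
Reagents that add atoms: divinylzinc, C=C[Zn]C=C
Why: Amino-alcohol-catalysed enantioselective addition of an alkenylzinc reagent to an aryl aldehyde, in which the ligand–zinc chelate delivers vinyl to the Si face and should set the carbinol as S under catalyst control, the remote stereocentres being too far away to interfere.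

Step 12
Reactants: 18 (S)-allylic alcohol
Product: 19 (R)-aryl(oxiran-2-yl)methanol, both oxirane epimers
Conditions: mCPBA, NaHCO3, CH2Cl2, 0 °C to rt
Reagents that add atoms: 3-chloroperoxybenzoic acid, OOC(=O)c1cccc(Cl)c1
Why: Hydroxyl-assisted peracid (Prilezhaev) epoxidation of the only alkene; both oxirane epimers are expected and both are carried on, since that carbon becomes a planar radical in step 23.

Step 13
Reactants: 5 2-allyl-4-bromo-6-methoxyphenol; 3 [3-methoxy-4-(triisopropylsilyloxy)phenyl]methanol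
Product: 20 {4-[(2-allyl-4-bromo-6-methoxyphenoxy)methyl]-2-methoxyphenoxy}triisopropylsilane
Conditions: PPh3, DIAD, THF, 0 °C to rt
Reagents that add atoms: none
Why: Mitsunobu etherification joins the hindered phenol and the electron-rich benzylic alcohol under neutral conditions that keep the aryl silyl ether, and puts in place the benzylic O–CH2 whose C–H bond is the insertion site of step 17.

Step 14
Reactants: 20 benzyl aryl ether
Product: 22 2-[5-bromo-3-methoxy-2-{[3-methoxy-4-(triisopropylsilyloxy)benzyl]oxy}phenyl]acetic acid, via arylacetaldehyde 21 (not isolated)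
Conditions: O3, MeCN/H2O (9:1), 0 °C; then NaClO2, NaH2PO4, 2-methyl-2-butene, 0 °C to rt
Reagents that add atoms: ozone, O=[O+][O-]; water, O; sodium chlorite, [Na+].[O-]Cl=O
Why: Same telescoped ozonolysis–Pinnick oxidation as in step 5, the terminal alkene reacting far faster with ozone than the benzylic ether or the arenes.

Step 15
Reactants: 22 arylacetic acid
Product: 23 methyl 2-[5-bromo-3-methoxy-2-{[3-methoxy-4-(triisopropylsilyloxy)benzyl]oxy}phenyl]acetate
Conditions: Me3SiCHN2, toluene/MeOH, 0 °C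
Reagents that add atoms: trimethylsilyldiazomethane, C[Si](C)(C)C=[N+]=[N-]
Why: Methyl ester formation with trimethylsilyldiazomethane under neutral conditions.

Step 16
Reactants: 23 methyl arylacetate
Product: 24 methyl 2-diazo-2-[5-bromo-3-methoxy-2-{[3-methoxy-4-(triisopropylsilyloxy)benzyl]oxy}phenyl]acetate
Conditions: p-ABSA, DBU, MeCN, 0 °C to rt
Reagents that add atoms: 4-acetamidobenzenesulfonyl azide, CC(=O)Nc1ccc(cc1)S(=O)(=O)N=[N+]=[N-]
Why: Regitz diazo transfer to the benzylic, ester-activated methylene gives the donor–acceptor aryldiazoacetate.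

Step 17
Reactants: 24 aryldiazoacetate
Product: 25 methyl (2S,3R)-5-bromo-7-methoxy-2-[3-methoxy-4-(triisopropylsilyloxy)phenyl]-2,3-dihydro-1-benzofuran-3-carboxylate (2,3-cis)
Conditions: Rh2(R-PTTL)4 [dirhodium tetrakis(N-phthaloyl-(R)-tert-leucinate), 2 mol%], toluene, −78 °C
Reagents that add atoms: none
Why: Dirhodium-carbenoid intramolecular 1,5 C–H insertion into the electron-rich benzylic ether C–H closes the dihydrobenzofuran, and with N-phthaloyl-tert-leucinate catalysts this insertion is cis-selective and enantioselective, the chiral carboxylate pocket fixing the approach of the C–H bond so that both centres (2S,3R) should be set at once under kinetic control.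

Step 18
Reactants: 25 cis-dihydrobenzofuran ester
Product: 26 [(2S,3S)-5-bromo-7-methoxy-2-[3-methoxy-4-(triisopropylsilyloxy)phenyl]-2,3-dihydro-1-benzofuran-3-yl]methanol
Conditions: i-Bu2AlH, CH2Cl2, −78 °C; Rochelle salt
Reagents that add atoms: none
Why: Low-temperature DIBAL-H reduction is non-basic, so the less stable cis ester should be reduced to the primary alcohol without epimerisation at C3 (3S by priority change only).

Step 19
Reactants: 26 cis-dihydrobenzofuran alcohol
Product: 27 tert-butyldimethylsilyl ether of 26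
Conditions: t-BuMe2SiCl, imidazole, DMF, rt
Reagents that add atoms: tert-butyldimethylsilyl chloride, CC(C)(C)[Si](C)(C)Cl
Why: Silylation of the primary alcohol keeps it apart from the allylic alcohol made in the next step.

Step 20
Reactants: 27 aryl bromide; 28 (E)-3-(4,4,5,5-tetramethyl-1,3,2-dioxaborolan-2-yl)prop-2-en-1-ol
Product: 29 (E)-3-[(2S,3S)-3-(tert-butyldimethylsilyloxymethyl)-7-methoxy-2-[3-methoxy-4-(triisopropylsilyloxy)phenyl]-2,3-dihydro-1-benzofuran-5-yl]prop-2-en-1-ol
Conditions: Pd(OAc)2 (5 mol%), SPhos, K3PO4, THF/H2O, 50 °C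
Reagents that add atoms: none
Why: Suzuki–Miyaura coupling of the electron-rich aryl bromide with the E-alkenylboronate proceeds with retention of alkene geometry and delivers the cinnamyl alcohol directly, phosphate base at 50 °C leaving both silyl ethers.

Step 21
Reactants: 29 eastern allylic alcohol
Product: 30 eastern (E)-allylic bromide
Conditions: CBr4, PPh3, 2,6-lutidine, CH2Cl2, −20 °C; used at once
Reagents that add atoms: carbon tetrabromide, BrC(Br)(Br)Br
Why: Appel bromination converts the allylic alcohol into the bromide by SN2 at the primary carbon under buffered, non-acidic conditions.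

Step 22
Reactants: 19 epoxy alcohol (both oxirane epimers); 30 eastern allylic bromide
Product: 31 epoxy (E)-cinnamyl ether, (R) at the ether carbon, both oxirane epimers
Conditions: NaH, Bu4NI (cat.), THF/DMF, −20 to 0 °C, bromide present from the start
Reagents that add atoms: none
Why: Williamson etherification in which the sodium alkoxide is generated in the presence of the highly reactive allylic bromide at low temperature so that O-alkylation should outrun epoxide migration, and no stereocentre is touched.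

Step 23
Reactants: 31 epoxy (E)-cinnamyl ether (both oxirane epimers)
Product: 33 fully protected (1S,3aR,4S,6aR)-furofuran, via benzylic iodide 32 (not isolated)
Conditions: Cp2TiCl2 (2.5 equiv), Zn dust, THF, rt, slow addition to 31; then I2, 60 °C
Reagents that add atoms: none
Why: Cp2TiCl (trivalent titanium) transfers one electron to the oxirane and cleaves its more substituted C–O bond, so either oxirane epimer gives the same planar secondary β-titanoxy radical; this adds 5-exo-trig to the proximal carbon of the styrenyl double bond (closing tetrahydrofuran ring 1 and forming the bridgehead–bridgehead C–C bond) and leaves a benzylic radical, para to the dihydrobenzofuran oxygen, that is captured by a second Cp2TiCl. Iodine then turns the benzyl–titanium bond into a benzylic iodide, which ionises with help of the para oxygen and is closed by the neighbouring titanium alkoxide (5-exo-tet-type SN1 etherification, ring 2, the O–CH(aryl) bond). The closest known reaction type is the titanocene-mediated radical cyclisation of epoxy cinnamyl ethers with iodine quench, which gives exo,exo-2,6-diaryl-3,7-dioxabicyclo[3.3.0]octanes. The existing ether carbon controls the two bridgeheads: in the chair-like 5-exo transition state its aryl group is pseudo-equatorial, which should give the 2,3-trans, 3,4-cis tetrahydrofuran, the only arrangement that can close ring 2; the last centre is set in that closure, where the aryl group takes the convex (exo) face of the forming cis-fused bicycle. The step needs cyclisation to outrun reduction of the first radical (deoxygenation to the alkene), which the fast 5-exo addition to an electron-rich styrene and the slow addition of Cp2TiCl secure, and it needs no control at the oxirane carbon, so the epimer mixture should converge on one product.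

Step 24
Reactants: 33 fully protected furofuran
Product: 34 tris-TIPS triol (1R,2S-diol side chain and dihydrobenzofuran CH2OH free)
Conditions: PPTS, MeOH/CH2Cl2, 40 °C
Reagents that add atoms: none
Why: Mild acid-catalysed methanolysis removes the acetonide and the primary TBS ether, while the aryl TIPS ethers and the benzylic ring ethers, which need stronger acid to ionise, should remain.

Step 25
Reactants: 34 tris-TIPS triol
Product: 35 tris-TIPS (2S)-β-hydroxy ketone
Conditions: MnO2 (activated, excess), CH2Cl2, rt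
Reagents that add atoms: none
Why: Activated MnO2 oxidises the electron-rich benzylic secondary alcohol and leaves the two primary aliphatic alcohols, under neutral heterogeneous conditions that should not enolise the new alpha-aryl ketone, so the 2S centre is kept.

Step 26
Reactants: 35 tris-TIPS β-hydroxy ketone
Product: 36 CNP0174045.1 (target)
Conditions: Bu4NF, AcOH (1:1), THF, 0 °C
Reagents that add atoms: none
Why: Fluoride cleavage of the three aryl silyl ethers, buffered with acetic acid so that neither phenoxide nor basic fluoride should epimerise the alpha-aryl β-hydroxy ketone or trigger retro-aldol loss of formaldehyde.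

**Compound list**

1 | vanillin (4-hydroxy-3-methoxybenzaldehyde) | COc1cc(C=O)ccc1O | starting material
2 | 3-methoxy-4-(triisopropylsilyloxy)benzaldehyde | COc1cc(C=O)ccc1O[Si](C(C)C)(C(C)C)C(C)C | intermediate
3 | [3-methoxy-4-(triisopropylsilyloxy)phenyl]methanol | COc1cc(CO)ccc1O[Si](C(C)C)(C(C)C)C(C)C | intermediate
4 | 2-allyl-6-methoxyphenol | C=CCc1cccc(OC)c1O | starting material
5 | 2-allyl-4-bromo-6-methoxyphenol | C=CCc1cc(Br)cc(OC)c1O | intermediate
6 | (2-allyl-4-bromo-6-methoxyphenoxy)triisopropylsilane | C=CCc1cc(Br)cc(OC)c1O[Si](C(C)C)(C(C)C)C(C)C | intermediate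
7 | 2-[5-bromo-3-methoxy-2-(triisopropylsilyloxy)phenyl]acetaldehyde | O=CCc1cc(Br)cc(OC)c1O[Si](C(C)C)(C(C)C)C(C)C | intermediate (not isolated)
8 | 2-[5-bromo-3-methoxy-2-(triisopropylsilyloxy)phenyl]acetic acid | OC(=O)Cc1cc(Br)cc(OC)c1O[Si](C(C)C)(C(C)C)C(C)C | intermediate
9 | (R)-4-benzyl-1,3-oxazolidin-2-one | O=C1N[C@H](Cc2ccccc2)CO1 | starting material
10 | mixed anhydride of 8 with pivalic acid | CC(C)(C)C(=O)OC(=O)Cc1cc(Br)cc(OC)c1O[Si](C(C)C)(C(C)C)C(C)C | intermediate (not isolated)
11 | (R)-4-benzyl-3-{2-[5-bromo-3-methoxy-2-(triisopropylsilyloxy)phenyl]acetyl}-1,3-oxazolidin-2-one | O=C(Cc1cc(Br)cc(OC)c1O[Si](C(C)C)(C(C)C)C(C)C)N1C(=O)OC[C@H]1Cc1ccccc1 | intermediate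
12 | (Z)-dibutylboron enolate of 11 | CCCCB(CCCC)O/C(=C\c1cc(Br)cc(OC)c1O[Si](C(C)C)(C(C)C)C(C)C)N1C(=O)OC[C@H]1Cc1ccccc1 | intermediate (not isolated)
13 | (R)-4-benzyl-3-[(2R,3R)-2-[5-bromo-3-methoxy-2-(triisopropylsilyloxy)phenyl]-3-hydroxy-3-[3-methoxy-4-(triisopropylsilyloxy)phenyl]propanoyl]-1,3-oxazolidin-2-one | COc1cc([C@H](O)[C@H](C(=O)N3C(=O)OC[C@H]3Cc3ccccc3)c2cc(Br)cc(OC)c2O[Si](C(C)C)(C(C)C)C(C)C)ccc1O[Si](C(C)C)(C(C)C)C(C)C | intermediate
14 | (1R,2S)-2-[5-bromo-3-methoxy-2-(triisopropylsilyloxy)phenyl]-1-[3-methoxy-4-(triisopropylsilyloxy)phenyl]propane-1,3-diol | COc1cc([C@H](O)[C@H](CO)c2cc(Br)cc(OC)c2O[Si](C(C)C)(C(C)C)C(C)C)ccc1O[Si](C(C)C)(C(C)C)C(C)C | intermediate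
15 | (4R,5S)-5-[5-bromo-3-methoxy-2-(triisopropylsilyloxy)phenyl]-4-[3-methoxy-4-(triisopropylsilyloxy)phenyl]-2,2-dimethyl-1,3-dioxane | COc1cc([C@@H]3OC(C)(C)OC[C@@H]3c2cc(Br)cc(OC)c2O[Si](C(C)C)(C(C)C)C(C)C)ccc1O[Si](C(C)C)(C(C)C)C(C)C | intermediate
16 | aryllithium from 15 (lithium in place of bromine) | COc1cc([C@@H]3OC(C)(C)OC[C@@H]3c2cc([Li])cc(OC)c2O[Si](C(C)C)(C(C)C)C(C)C)ccc1O[Si](C(C)C)(C(C)C)C(C)C | intermediate (not isolated)
17 | 3-methoxy-5-[(4R,5S)-4-[3-methoxy-4-(triisopropylsilyloxy)phenyl]-2,2-dimethyl-1,3-dioxan-5-yl]-4-(triisopropylsilyloxy)benzaldehyde | COc1cc([C@@H]3OC(C)(C)OC[C@@H]3c2cc(C=O)cc(OC)c2O[Si](C(C)C)(C(C)C)C(C)C)ccc1O[Si](C(C)C)(C(C)C)C(C)C | intermediate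
18 | (S)-1-{3-methoxy-5-[(4R,5S)-4-[3-methoxy-4-(triisopropylsilyloxy)phenyl]-2,2-dimethyl-1,3-dioxan-5-yl]-4-(triisopropylsilyloxy)phenyl}prop-2-en-1-ol | COc1cc([C@@H]3OC(C)(C)OC[C@@H]3c2cc([C@@H](O)C=C)cc(OC)c2O[Si](C(C)C)(C(C)C)C(C)C)ccc1O[Si](C(C)C)(C(C)C)C(C)C | intermediate
19 | (R)-{aryl of 18}[(2RS)-oxiran-2-yl]methanol, both oxirane epimers | COc1cc([C@@H]3OC(C)(C)OC[C@@H]3c2cc([C@@H](O)C4CO4)cc(OC)c2O[Si](C(C)C)(C(C)C)C(C)C)ccc1O[Si](C(C)C)(C(C)C)C(C)C | intermediate
20 | {4-[(2-allyl-4-bromo-6-methoxyphenoxy)methyl]-2-methoxyphenoxy}triisopropylsilane | C=CCc1cc(Br)cc(OC)c1OCc1ccc(O[Si](C(C)C)(C(C)C)C(C)C)c(OC)c1 | intermediate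
21 | 2-[5-bromo-3-methoxy-2-{[3-methoxy-4-(triisopropylsilyloxy)benzyl]oxy}phenyl]acetaldehyde | O=CCc1cc(Br)cc(OC)c1OCc1ccc(O[Si](C(C)C)(C(C)C)C(C)C)c(OC)c1 | intermediate (not isolated)
22 | 2-[5-bromo-3-methoxy-2-{[3-methoxy-4-(triisopropylsilyloxy)benzyl]oxy}phenyl]acetic acid | OC(=O)Cc1cc(Br)cc(OC)c1OCc1ccc(O[Si](C(C)C)(C(C)C)C(C)C)c(OC)c1 | intermediate
23 | methyl 2-[5-bromo-3-methoxy-2-{[3-methoxy-4-(triisopropylsilyloxy)benzyl]oxy}phenyl]acetate | COC(=O)Cc1cc(Br)cc(OC)c1OCc1ccc(O[Si](C(C)C)(C(C)C)C(C)C)c(OC)c1 | intermediate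
24 | methyl 2-diazo-2-[5-bromo-3-methoxy-2-{[3-methoxy-4-(triisopropylsilyloxy)benzyl]oxy}phenyl]acetate | COC(=O)C(=[N+]=[N-])c1cc(Br)cc(OC)c1OCc1ccc(O[Si](C(C)C)(C(C)C)C(C)C)c(OC)c1 | intermediate
25 | methyl (2S,3R)-5-bromo-7-methoxy-2-[3-methoxy-4-(triisopropylsilyloxy)phenyl]-2,3-dihydro-1-benzofuran-3-carboxylate (cis) | Brc1cc(OC)c2c(c1)[C@@H](C(=O)OC)[C@@H](c1ccc(O[Si](C(C)C)(C(C)C)C(C)C)c(OC)c1)O2 | intermediate
26 | [(2S,3S)-5-bromo-7-methoxy-2-[3-methoxy-4-(triisopropylsilyloxy)phenyl]-2,3-dihydro-1-benzofuran-3-yl]methanol | Brc1cc(OC)c2c(c1)[C@@H](CO)[C@@H](c1ccc(O[Si](C(C)C)(C(C)C)C(C)C)c(OC)c1)O2 | intermediate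
27 | (2S,3S)-5-bromo-3-(tert-butyldimethylsilyloxymethyl)-7-methoxy-2-[3-methoxy-4-(triisopropylsilyloxy)phenyl]-2,3-dihydro-1-benzofuran | Brc1cc(OC)c2c(c1)[C@@H](CO[Si](C)(C)C(C)(C)C)[C@@H](c1ccc(O[Si](C(C)C)(C(C)C)C(C)C)c(OC)c1)O2 | intermediate
28 | (E)-3-(4,4,5,5-tetramethyl-1,3,2-dioxaborolan-2-yl)prop-2-en-1-ol | OC/C=C/B1OC(C)(C)C(C)(C)O1 | starting material
29 | (E)-3-[(2S,3S)-3-(tert-butyldimethylsilyloxymethyl)-7-methoxy-2-[3-methoxy-4-(triisopropylsilyloxy)phenyl]-2,3-dihydro-1-benzofuran-5-yl]prop-2-en-1-ol | OC/C=C/c1cc(OC)c2c(c1)[C@@H](CO[Si](C)(C)C(C)(C)C)[C@@H](c1ccc(O[Si](C(C)C)(C(C)C)C(C)C)c(OC)c1)O2 | intermediate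
30 | (2S,3S)-5-[(E)-3-bromoprop-1-enyl]-3-(tert-butyldimethylsilyloxymethyl)-7-methoxy-2-[3-methoxy-4-(triisopropylsilyloxy)phenyl]-2,3-dihydro-1-benzofuran | BrC/C=C/c1cc(OC)c2c(c1)[C@@H](CO[Si](C)(C)C(C)(C)C)[C@@H](c1ccc(O[Si](C(C)C)(C(C)C)C(C)C)c(OC)c1)O2 | intermediate
31 | ether of 19 with 30: (R)-aryl(oxiran-2-yl)methyl (E)-3-(dihydrobenzofuran-5-yl)prop-2-enyl ether, both oxirane epimers | COc1cc([C@@H]3OC(C)(C)OC[C@@H]3c2cc([C@@H](OC/C=C/c3cc(OC)c4c(c3)[C@@H](CO[Si](C)(C)C(C)(C)C)[C@@H](c3ccc(O[Si](C(C)C)(C(C)C)C(C)C)c(OC)c3)O4)C3CO3)cc(OC)c2O[Si](C(C)C)(C(C)C)C(C)C)ccc1O[Si](C(C)C)(C(C)C)C(C)C | intermediate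
32 | (2S,3R,4R)-2-aryl-3-(hydroxymethyl)-4-[iodo(dihydrobenzofuran-5-yl)methyl]tetrahydrofuran, drawn as the free alcohol (titanium alkoxide in the flask), CHI carbon undefined | COc1cc([C@@H]5OC(C)(C)OC[C@@H]5c2cc([C@H]3OC[C@H](C(I)c4cc(OC)c6c(c4)[C@@H](CO[Si](C)(C)C(C)(C)C)[C@@H](c4ccc(O[Si](C(C)C)(C(C)C)C(C)C)c(OC)c4)O6)[C@@H]3CO)cc(OC)c2O[Si](C(C)C)(C(C)C)C(C)C)ccc1O[Si](C(C)C)(C(C)C)C(C)C | intermediate (not isolated)
33 | (1S,3aR,4S,6aR)-1-(western aryl)-4-(eastern dihydrobenzofuran-5-yl)tetrahydro-1H,3H-furo[3,4-c]furan carrying three aryl TIPS ethers, the TBS ether and the acetonide | COc1cc([C@@H]5OC(C)(C)OC[C@@H]5c2cc([C@H]3OC[C@H]4[C@@H]3CO[C@@H]4c3cc(OC)c4c(c3)[C@@H](CO[Si](C)(C)C(C)(C)C)[C@@H](c3ccc(O[Si](C(C)C)(C(C)C)C(C)C)c(OC)c3)O4)cc(OC)c2O[Si](C(C)C)(C(C)C)C(C)C)ccc1O[Si](C(C)C)(C(C)C)C(C)C | intermediate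
34 | tris-TIPS triol: (1R,2S)-propane-1,3-diol side chain and dihydrobenzofuran CH2OH free | COc1cc([C@H](O)[C@H](CO)c2cc([C@H]3OC[C@H]4[C@@H]3CO[C@@H]4c3cc(OC)c4c(c3)[C@@H](CO)[C@@H](c3ccc(O[Si](C(C)C)(C(C)C)C(C)C)c(OC)c3)O4)cc(OC)c2O[Si](C(C)C)(C(C)C)C(C)C)ccc1O[Si](C(C)C)(C(C)C)C(C)C | intermediate
35 | tris-TIPS ether of the target ((2S)-3-hydroxy-1-aryl-2-arylpropan-1-one) | COc1cc(C(=O)[C@H](CO)c2cc([C@H]3OC[C@H]4[C@@H]3CO[C@@H]4c3cc(OC)c4c(c3)[C@@H](CO)[C@@H](c3ccc(O[Si](C(C)C)(C(C)C)C(C)C)c(OC)c3)O4)cc(OC)c2O[Si](C(C)C)(C(C)C)C(C)C)ccc1O[Si](C(C)C)(C(C)C)C(C)C | intermediate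
36 | CNP0174045.1: (2S)-3-hydroxy-1-(4-hydroxy-3-methoxyphenyl)-2-{2-hydroxy-5-[(1S,3aR,4S,6aR)-4-[(2S,3S)-2-(4-hydroxy-3-methoxyphenyl)-3-(hydroxymethyl)-7-methoxy-2,3-dihydro-1-benzofuran-5-yl]tetrahydro-1H,3H-furo[3,4-c]furan-1-yl]-3-methoxyphenyl}propan-1-one | COc1cc(C(=O)[C@H](CO)c2cc([C@H]3OC[C@H]4[C@@H]3CO[C@@H]4c3cc(OC)c4c(c3)[C@@H](CO)[C@@H](c3ccc(O)c(OC)c3)O4)cc(OC)c2O)ccc1O | target

**Step count and risks**

Total step count: 26.
Longest linear sequence: 16 steps (steps 1, 2 and 13 to 26).

Steps most likely to fail: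

1. Step 23 (key step). What may go wrong: the benzylic radical is reduced and protonated before iodine can act, so that only ring 1 forms; the oxirane-derived radical is reduced and eliminated (deoxygenation) before it cyclises; or the ether closure shows poor facial control. Fallback (C–H oxidation in place of the radical–polar crossover): from 31 the Cp2TiCl cyclisation is run with a proton quench (aqueous NaH2PO4 in place of I2), which should give the ring 1 product, the (2S,3R,4R)-tetrahydrofuran alcohol F1 with a benzylic CH2. DDQ (CH2Cl2/pH 7 buffer, 0 °C) then abstracts hydride from this methylene, which is para to the dihydrobenzofuran oxygen on the most electron-rich ring, and the primary alcohol traps the cation (oxidative benzylic etherification), returning to the route at 33.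

2. Step 22. What may go wrong: epoxide migration in the alkoxide (Payne rearrangement) followed by alkylation at the wrong oxygen, and ionisation or elimination of the allylic bromide. Fallback (π-allyl palladium chemistry in place of SN2): from 29, ClCO2Me and pyridine give the allylic methyl carbonate F2. Zerovalent-palladium-catalysed allylic etherification of the zinc alkoxide of 19 (Et2Zn, Pd(OAc)2, 2-(di-tert-butylphosphino)biphenyl, THF, rt) should then give the linear E ether, returning at 31 without a free alkali alkoxide and without bromide 30.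

3. Step 11. What may go wrong: slow or poorly face-selective vinyl transfer to the electron-rich aldehyde. Fallback (kinetic resolution in place of asymmetric addition): from 17, CH2=CHMgBr (THF, −78 °C) gives the allylic alcohol F3 as both carbinol epimers. Sharpless kinetic-resolution epoxidation (Ti(OiPr)4, D-(−)-diisopropyl tartrate, t-BuOOH, 4 Å sieves, CH2Cl2, −20 °C) should epoxidise only the S-carbinol epimer, which returns directly at 19 (as its erythro epimer, step 12 being skipped); the unreacted R-carbinol epimer is separated.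

**Further compounds**

F1 | step 23 | [(2S,3R,4R)-2-(western aryl)-4-(eastern dihydrobenzofuran-5-ylmethyl)tetrahydrofuran-3-yl]methanol (protecting groups as in 31) | COc1cc([C@@H]5OC(C)(C)OC[C@@H]5c2cc([C@H]3OC[C@H](Cc4cc(OC)c6c(c4)[C@@H](CO[Si](C)(C)C(C)(C)C)[C@@H](c4ccc(O[Si](C(C)C)(C(C)C)C(C)C)c(OC)c4)O6)[C@@H]3CO)cc(OC)c2O[Si](C(C)C)(C(C)C)C(C)C)ccc1O[Si](C(C)C)(C(C)C)C(C)C
F2 | step 22 | methyl carbonate of 29 ((E)-allylic methyl carbonate) | COC(=O)OC/C=C/c1cc(OC)c2c(c1)[C@@H](CO[Si](C)(C)C(C)(C)C)[C@@H](c1ccc(O[Si](C(C)C)(C(C)C)C(C)C)c(OC)c1)O2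
F3 | step 11 | (1RS)-1-aryl-prop-2-en-1-ol, both carbinol epimers of 18 | COc1cc([C@@H]3OC(C)(C)OC[C@@H]3c2cc(C(O)C=C)cc(OC)c2O[Si](C(C)C)(C(C)C)C(C)C)ccc1O[Si](C(C)C)(C(C)C)C(C)C
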